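Ring B is opened at C6–C7 (labdane numbering) by recognising its C6(O)–C7H2–C8=C9 array as the product of a [1,3]-acyl shift. A cis-fused 2-vinylcyclobutanone (C5–C6(=O)–C9–C10, vinyl C8=C7 on C9) is built on the C5=C10 alkene derived from silylated actinol: a dichloroketene [2+2] cycloaddition sets C5 and C10 from the purchased C2 stereocentre, then C9 is alkylated and vinylated. On heating, C6 migrates from C9 to C7: ring B closes, the tetrasubstituted C8=C9 alkene forms regiospecifically and the cis ring fusion is retained. Hydride addition from the open face then sets C6; the butenolide is coupled on last.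

Key step: step 9

Remark (assumption): (4R,6R)-actinol is taken as a purchasable chiral building block; its methyl-bearing stereocentre is erased in step 2, so only its carbinol centre (C2 of the target) is used.
Remark (numbering): labdane numbering of the target is used for all intermediates: ring A = C1–C5 and C10, ring B = C5–C10, C11–C12 = ethylene link, C13–C16 = butenolide (C15 carbonyl, C16 OCH2), C17 = CH2O on C8, C18 and C19 = methyls on C4, C20 = methyl on C10; β is the face of C20, α the opposite face.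

Step 1
Reactants: 1 (4R,6R)-4-hydroxy-2,2,6-trimethylcyclohexan-1-one ((4R,6R)-actinol)
Product: 2 (4R,6R)-4-[(tert-butyldiphenylsilyl)oxy]-2,2,6-trimethylcyclohexan-1-one
Conditions: t-BuPh2SiCl, imidazole, DMF, rt
Reagents that add atoms: tert-butyl(chloro)diphenylsilane CC(C)(C)[Si](Cl)(c1ccccc1)c1ccccc1
Why: Silyl ether formation protects the C2 hydroxyl with a group that should survive every later step and that fixes the ring conformation used in step 4.

Step 2
Reactants: 2 (4R,6R)-4-[(tert-butyldiphenylsilyl)oxy]-2,2,6-trimethylcyclohexan-1-one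
Product: 4 (R)-4-[(tert-butyldiphenylsilyl)oxy]-2,6,6-trimethylcyclohex-1-en-1-yl trifluoromethanesulfonate, via lithium enolate 3 (not isolated)
Conditions: LiN(iPr)2, THF, −78 to 0 °C; then PhNTf2, 0 °C to rt
Reagents that add atoms: N-phenylbis(trifluoromethanesulfonimide) O=S(=O)(N(c1ccccc1)S(=O)(=O)C(F)(F)F)C(F)(F)F
Why: Enol triflate formation is regiospecific because only C10 carries an α-hydrogen (C4 is quaternary), and it deliberately erases the C10 stereocentre of actinol.

Step 3
Reactants: 4 (R)-4-[(tert-butyldiphenylsilyl)oxy]-2,6,6-trimethylcyclohex-1-en-1-yl trifluoromethanesulfonate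
Product: 5 (R)-tert-butyldiphenyl[(3,5,5-trimethylcyclohex-3-en-1-yl)oxy]silane (ring A alkene, C5=C10)
Conditions: Pd(OAc)2 (cat.), PPh3, HCO2H, Bu3N, DMF, 60 °C
Reagents that add atoms: none
Why: Palladium-catalysed formate reduction (hydrogenolysis) of the enol triflate should give the trisubstituted C5=C10 alkene without touching the silyl ether.

Step 4
Reactants: 5 (R)-tert-butyldiphenyl[(3,5,5-trimethylcyclohex-3-en-1-yl)oxy]silane
Product: 6 cis-fused dichlorocyclobutanone 3-[(tert-butyldiphenylsilyl)oxy]-8,8-dichloro-1,5,5-trimethylbicyclo[4.2.0]octan-7-one (C7 of this name = C6 on C5; C8 = C9 on C10; O-2, C6 and C9 α; H-5 and C20 β)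
Conditions: Cl3CCOCl, activated Zn dust, Et2O/DME, 35 °C
Reagents that add atoms: trichloroacetyl chloride ClC(Cl)(Cl)C(Cl)=O, as source of dichloroketene ClC(Cl)=C=O
Why: Ketene–alkene [2+2] cycloaddition: the carbonyl carbon should bond to the less substituted C5 and the CCl2 carbon to C10, suprafacial addition makes the ring fusion cis, and the ketene should add anti to the pseudoaxial C4 methyl of the half-chair with equatorial silyloxy group, that is syn to the C2 oxygen, which sets C5 (H β) and C10 (methyl β) from C2.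

Step 5
Reactants: 6 cis-fused dichlorocyclobutanone
Product: 7 cyclobutanone 3-[(tert-butyldiphenylsilyl)oxy]-1,5,5-trimethylbicyclo[4.2.0]octan-7-one (configuration as in 6; C9 is CH2)
Conditions: Zn dust, AcOH, 60 °C
Reagents that add atoms: none
Why: Zinc reduction of the α,α-dichloroketone (through the zinc enolate) should remove both chlorines, and the cis fusion is safe because it is the only low-strain fusion of a bicyclo[4.2.0]octanone.

Step 6
Reactants: 7 cyclobutanone 3-[(tert-butyldiphenylsilyl)oxy]-1,5,5-trimethylbicyclo[4.2.0]octan-7-one; 8 tert-butyl(2-iodoethoxy)dimethylsilane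
Product: 10 C9-alkylated cyclobutanone carrying the C11–C12 chain 2-[(tert-butyldimethylsilyl)oxy]ethyl on C9 (chain β, H-9 α), via lithium enolate 9 (not isolated)
Conditions: LiN(iPr)2, THF, −78 °C; then 8, DMPU, −78 to −20 °C
Reagents that add atoms: none
Why: Kinetic enolate alkylation (SN2): the base should remove a C9 proton because the C5 proton lies between two quaternary carbons, and the iodide should enter on the convex β face to give a C9 configuration that is only temporary.

Step 7
Reactants: 11 2-bromoprop-2-en-1-ol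
Product: 12 [(2-bromoprop-2-en-1-yl)oxy](tert-butyl)diphenylsilane
Conditions: t-BuPh2SiCl, imidazole, CH2Cl2, rt
Reagents that add atoms: tert-butyl(chloro)diphenylsilane CC(C)(C)[Si](Cl)(c1ccccc1)c1ccccc1
Why: Silyl ether formation gives the C7–C8–C17 alkenyl bromide with C17 already at the alcohol oxidation level.

Step 8
Reactants: 10 C9-alkylated cyclobutanone; 12 [(2-bromoprop-2-en-1-yl)oxy](tert-butyl)diphenylsilane
Product: 14 2-vinylcyclobutanone with quaternary C9 bearing 3-[(tert-butyldiphenylsilyl)oxy]prop-1-en-2-yl (C8(=C7H2)C17, β) and 2-[(tert-butyldimethylsilyl)oxy]ethyl (C11–C12, α), via lithium enolate 13 (not isolated)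
Conditions: Pd2(dba)3 (cat.), [HP(t-Bu)3]BF4 (cat.), LiN(SiMe3)2, toluene/THF, rt to 60 °C
Reagents that add atoms: none
Why: Palladium-catalysed α-alkenylation of a ketone enolate should couple the C9 enolate with the alkenyl bromide on the convex face and so forge the quaternary C9 that carries the C8=C7 vinyl unit; the configuration at C9 is of no consequence because C9 becomes trigonal in step 9.

Step 9
Reactants: 14 2-vinylcyclobutanone with quaternary C9
Product: 15 12-[(tert-butyldimethylsilyl)oxy]-2α,17-bis[(tert-butyldiphenylsilyl)oxy]-13,14,15,16-tetranor-5β-labd-8-en-6-one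
Conditions: toluene (degassed), 150 °C, sealed tube
Reagents that add atoms: none
Why: Thermal [1,3]-acyl shift (vinylcyclobutanone to cyclohex-3-enone rearrangement): the strained C6–C9 bond, which is α to the carbonyl, allylic and attached to a fully substituted carbon, should cleave to an acyl/allyl radical pair that recombines at the other allyl terminus C7. The closest known reaction type is the thermal ring enlargement of 2-vinylcyclobutanones and its alkoxide-accelerated cyclobutanol variant. Ring B closes as a four-to-six ring enlargement in which C6 stays bonded to C5 and travels suprafacially across the C9–C8–C7 allyl unit, a formal 6-endo recombination at the CH2 terminus. No stereocentre is created: C9 becomes trigonal while C5 and C10 are untouched, so the cis ring fusion set by the [2+2] step is carried into the octalin. The step needs cleavage of C6–C9 rather than C5–C6 (secured by the allylic, fully substituted C9), recombination at C7 rather than back at C9 (secured by loss of the cyclobutane strain), and no drift of the new alkene into conjugation or epimerisation at C5 (secured by neutral, base-free conditions). The C6 carbonyl, the C7 methylene and the tetrasubstituted C8=C9 alkene thus appear in one operation with no regioisomer possible.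

Step 10
Reactants: 15 12-[(tert-butyldimethylsilyl)oxy]-2α,17-bis[(tert-butyldiphenylsilyl)oxy]-13,14,15,16-tetranor-5β-labd-8-en-6-one
Product: 16 12-[(tert-butyldimethylsilyl)oxy]-2α,17-bis[(tert-butyldiphenylsilyl)oxy]-13,14,15,16-tetranor-5β-labd-8-en-6α-ol
Conditions: NaBH4, CeCl3·7H2O, MeOH/THF, −78 to −40 °C
Reagents that add atoms: none
Why: Luche reduction (1,2-hydride addition): in the folded cis-octalone C6 is axial on ring A, whose axial C1–H and C3–H bonds shield the α face of the carbonyl, so hydride should add from the open β face and give the 6α-carbinol (H-6 β, hydroxyl trans to H-5).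

Step 11
Reactants: 16 12-[(tert-butyldimethylsilyl)oxy]-2α,17-bis[(tert-butyldiphenylsilyl)oxy]-13,14,15,16-tetranor-5β-labd-8-en-6α-ol
Product: 17 2α,17-bis[(tert-butyldiphenylsilyl)oxy]-13,14,15,16-tetranor-5β-labd-8-ene-6α,12-diol
Conditions: HF·pyridine, pyridine, THF, 0 °C
Reagents that add atoms: none
Why: Selective desilylation: the primary tert-butyldimethylsilyl ether should be cleaved far faster than the two tert-butyldiphenylsilyl ethers.

Step 12
Reactants: 17 2α,17-bis[(tert-butyldiphenylsilyl)oxy]-13,14,15,16-tetranor-5β-labd-8-ene-6α,12-diol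
Product: 18 2α,17-bis[(tert-butyldiphenylsilyl)oxy]-12-iodo-13,14,15,16-tetranor-5β-labd-8-en-6α-ol
Conditions: I2, PPh3, imidazole, CH2Cl2, 0 °C
Reagents that add atoms: iodine II
Why: Appel-type iodination should convert only the primary C12 alcohol, the hindered secondary C6 carbinol being much slower.

Step 13
Reactants: 18 2α,17-bis[(tert-butyldiphenylsilyl)oxy]-12-iodo-13,14,15,16-tetranor-5β-labd-8-en-6α-ol; 19 4-bromofuran-2(5H)-one
Product: 20 2α,17-bis[(tert-butyldiphenylsilyl)oxy]-6α-hydroxy-5β-labda-8,13-dien-15,16-olide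
Conditions: NiI2 (cat.), 4,4′-di-tert-butyl-2,2′-bipyridine, Zn dust, DMA, rt
Reagents that add atoms: none
Why: Nickel-catalysed reductive cross-electrophile coupling of an alkyl iodide with an alkenyl bromide should form the C12–C13 bond, tolerate the free C6 hydroxyl and install the butenolide intact.

Step 14
Reactants: 20 2α,17-bis[(tert-butyldiphenylsilyl)oxy]-6α-hydroxy-5β-labda-8,13-dien-15,16-olide
Product: 21 (2S,5R,6S,10S)-2α,6α,17-trihydroxy-5β-labda-8,13-dien-15,16-olide (target)
Conditions: Bu4NF, AcOH, THF, rt to 40 °C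
Reagents that add atoms: none
Why: Fluoride desilylation buffered with acetic acid should free the C2 and C17 hydroxyls without base damage to the butenolide.

Compound list
1 | (4R,6R)-4-hydroxy-2,2,6-trimethylcyclohexan-1-one ((4R,6R)-actinol) | CC1(C)C[C@H](O)C[C@@H](C)C1=O | starting material
2 | (4R,6R)-4-[(tert-butyldiphenylsilyl)oxy]-2,2,6-trimethylcyclohexan-1-one | CC1(C)C[C@H](O[Si](c2ccccc2)(c2ccccc2)C(C)(C)C)C[C@@H](C)C1=O | intermediate
3 | lithium enolate of 2 | [Li+].CC1(C)C[C@H](O[Si](c2ccccc2)(c2ccccc2)C(C)(C)C)CC(C)=C1[O-] | intermediate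
4 | (R)-4-[(tert-butyldiphenylsilyl)oxy]-2,6,6-trimethylcyclohex-1-en-1-yl trifluoromethanesulfonate | CC1(C)C[C@H](O[Si](c2ccccc2)(c2ccccc2)C(C)(C)C)CC(C)=C1OS(=O)(=O)C(F)(F)F | intermediate
5 | (R)-tert-butyldiphenyl[(3,5,5-trimethylcyclohex-3-en-1-yl)oxy]silane | CC1(C)C[C@H](O[Si](c2ccccc2)(c2ccccc2)C(C)(C)C)CC(C)=C1 | intermediate
6 | cis-fused 3-[(tert-butyldiphenylsilyl)oxy]-8,8-dichloro-1,5,5-trimethylbicyclo[4.2.0]octan-7-one (O-2, C6, C9 α; H-5, C20 β) | CC1(C)C[C@H](O[Si](c3ccccc3)(c3ccccc3)C(C)(C)C)C[C@]2(C)C(Cl)(Cl)C(=O)[C@H]12 | intermediate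
7 | cis-fused 3-[(tert-butyldiphenylsilyl)oxy]-1,5,5-trimethylbicyclo[4.2.0]octan-7-one | CC1(C)C[C@H](O[Si](c3ccccc3)(c3ccccc3)C(C)(C)C)C[C@]2(C)CC(=O)[C@H]12 | intermediate
8 | tert-butyl(2-iodoethoxy)dimethylsilane | CC(C)(C)[Si](C)(C)OCCI | starting material
9 | lithium enolate of 7 (C6=C9) | [Li+].CC1(C)C[C@H](O[Si](c3ccccc3)(c3ccccc3)C(C)(C)C)C[C@]2(C)C=C([O-])[C@H]12 | intermediate
10 | cyclobutanone 7 carrying 2-[(tert-butyldimethylsilyl)oxy]ethyl on C9 (chain β, H-9 α) | CC1(C)C[C@H](O[Si](c3ccccc3)(c3ccccc3)C(C)(C)C)C[C@]2(C)[C@@H](CCO[Si](C)(C)C(C)(C)C)C(=O)[C@H]12 | intermediate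
11 | 2-bromoprop-2-en-1-ol | OCC(Br)=C | starting material
12 | [(2-bromoprop-2-en-1-yl)oxy](tert-butyl)diphenylsilane | C=C(Br)CO[Si](c1ccccc1)(c1ccccc1)C(C)(C)C | intermediate
13 | lithium enolate of 10 (C6=C9) | [Li+].CC1(C)C[C@H](O[Si](c3ccccc3)(c3ccccc3)C(C)(C)C)C[C@]2(C)C(CCO[Si](C)(C)C(C)(C)C)=C([O-])[C@H]12 | intermediate
14 | 2-vinylcyclobutanone, quaternary C9 with β 3-[(tert-butyldiphenylsilyl)oxy]prop-1-en-2-yl and α 2-[(tert-butyldimethylsilyl)oxy]ethyl | CC1(C)C[C@H](O[Si](c3ccccc3)(c3ccccc3)C(C)(C)C)C[C@]2(C)[C@@](CCO[Si](C)(C)C(C)(C)C)(C(=C)CO[Si](c3ccccc3)(c3ccccc3)C(C)(C)C)C(=O)[C@H]12 | intermediate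
15 | 12-[(tert-butyldimethylsilyl)oxy]-2α,17-bis[(tert-butyldiphenylsilyl)oxy]-13,14,15,16-tetranor-5β-labd-8-en-6-one | CC1(C)C[C@H](O[Si](c3ccccc3)(c3ccccc3)C(C)(C)C)C[C@]2(C)C(CCO[Si](C)(C)C(C)(C)C)=C(CO[Si](c3ccccc3)(c3ccccc3)C(C)(C)C)CC(=O)[C@H]12 | intermediate
16 | 12-[(tert-butyldimethylsilyl)oxy]-2α,17-bis[(tert-butyldiphenylsilyl)oxy]-13,14,15,16-tetranor-5β-labd-8-en-6α-ol | CC1(C)C[C@H](O[Si](c3ccccc3)(c3ccccc3)C(C)(C)C)C[C@]2(C)C(CCO[Si](C)(C)C(C)(C)C)=C(CO[Si](c3ccccc3)(c3ccccc3)C(C)(C)C)C[C@H](O)[C@H]12 | intermediate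
17 | 2α,17-bis[(tert-butyldiphenylsilyl)oxy]-13,14,15,16-tetranor-5β-labd-8-ene-6α,12-diol | CC1(C)C[C@H](O[Si](c3ccccc3)(c3ccccc3)C(C)(C)C)C[C@]2(C)C(CCO)=C(CO[Si](c3ccccc3)(c3ccccc3)C(C)(C)C)C[C@H](O)[C@H]12 | intermediate
18 | 2α,17-bis[(tert-butyldiphenylsilyl)oxy]-12-iodo-13,14,15,16-tetranor-5β-labd-8-en-6α-ol | CC1(C)C[C@H](O[Si](c3ccccc3)(c3ccccc3)C(C)(C)C)C[C@]2(C)C(CCI)=C(CO[Si](c3ccccc3)(c3ccccc3)C(C)(C)C)C[C@H](O)[C@H]12 | intermediate
19 | 4-bromofuran-2(5H)-one | O=C1C=C(Br)CO1 | starting material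
20 | 2α,17-bis[(tert-butyldiphenylsilyl)oxy]-6α-hydroxy-5β-labda-8,13-dien-15,16-olide | CC1(C)C[C@H](O[Si](c3ccccc3)(c3ccccc3)C(C)(C)C)C[C@]2(C)C(CCC3=CC(=O)OC3)=C(CO[Si](c3ccccc3)(c3ccccc3)C(C)(C)C)C[C@H](O)[C@H]12 | intermediate
21 | (2S,5R,6S,10S)-2α,6α,17-trihydroxy-5β-labda-8,13-dien-15,16-olide | CC1(C)C[C@H](O)C[C@]2(C)C(CCC3=CC(=O)OC3)=C(CO)C[C@H](O)[C@H]12 | target

Total step count: 14. Longest linear sequence: 13 steps (steps 1–6 and 8–14; step 7 is a one-step side branch).

Steps most likely to fail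

Step 8 (α-alkenylation at C9). The reductive elimination has to join the alkenyl group to a fully substituted carbon next to quaternary C10 and may be too slow, so that reduction of the alkenyl bromide or enolisation elsewhere takes over. The fallback sets out from 7 and comes back at 15. The same palladium-catalysed α-alkenylation with 12 is run on 7, whose C9 is still a methylene, to give the mono-alkenylated cyclobutanone F1. Deprotonation with LiN(iPr)2 to the cross-conjugated dienolate and SN2 alkylation at C9 with iodide 8 then forge the quaternary carbon and give the C9-epimeric vinylcyclobutanone F2. Heated as in step 9, F2 converges on 15 because C9 becomes trigonal.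

Step 9 (thermal [1,3]-acyl shift). At the temperature needed the radical pair may lose carbon monoxide, or the cyclobutanone may revert to ketene and alkene. The fallback sets out from 14 and comes back at 15. NaBH4 reduction, with hydride from the convex β face, gives the cyclobutanol F3. Its potassium alkoxide (KH, 18-crown-6, THF, 25 to 65 °C) should undergo the alkoxide-accelerated vinylcyclobutane [1,3]-shift at far lower temperature to the 6β-cyclohexenol F4, with the oxygen in the outer position. Dess–Martin oxidation then returns enone 15.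

Step 10 (hydride addition to C6). Facial selectivity may erode if the octalone reacts through its ring-flipped conformer, in which the C20 methyl shields the β face, so that the 6β-alcohol forms. The fallback sets out from 15 and comes back at 16. The 6β-alcohol F4 is inverted by a Mitsunobu reaction (4-nitrobenzoic acid, diisopropyl azodicarboxylate, PPh3) to the 6α-(4-nitrobenzoate) F5, and methanolysis (K2CO3, MeOH) releases 16.

Further compounds
F1 | step 8 | mono-alkenylated cyclobutanone, 7 carrying 3-[(tert-butyldiphenylsilyl)oxy]prop-1-en-2-yl on C9 (β, H-9 α) | CC1(C)C[C@H](O[Si](c3ccccc3)(c3ccccc3)C(C)(C)C)C[C@]2(C)[C@@H](C(=C)CO[Si](c3ccccc3)(c3ccccc3)C(C)(C)C)C(=O)[C@H]12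
F2 | step 8 | C9-epimeric vinylcyclobutanone (C9 epimer of 14: alkenyl α, silyloxyethyl β) | CC1(C)C[C@H](O[Si](c3ccccc3)(c3ccccc3)C(C)(C)C)C[C@]2(C)[C@](CCO[Si](C)(C)C(C)(C)C)(C(=C)CO[Si](c3ccccc3)(c3ccccc3)C(C)(C)C)C(=O)[C@H]12
F3 | step 9 | cyclobutanol from 14 (C6 hydroxyl on the concave α face) | CC1(C)C[C@H](O[Si](c3ccccc3)(c3ccccc3)C(C)(C)C)C[C@]2(C)[C@@](CCO[Si](C)(C)C(C)(C)C)(C(=C)CO[Si](c3ccccc3)(c3ccccc3)C(C)(C)C)[C@H](O)[C@H]12
F4 | step 9 | 12-[(tert-butyldimethylsilyl)oxy]-2α,17-bis[(tert-butyldiphenylsilyl)oxy]-13,14,15,16-tetranor-5β-labd-8-en-6β-ol | CC1(C)C[C@H](O[Si](c3ccccc3)(c3ccccc3)C(C)(C)C)C[C@]2(C)C(CCO[Si](C)(C)C(C)(C)C)=C(CO[Si](c3ccccc3)(c3ccccc3)C(C)(C)C)C[C@@H](O)[C@H]12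
F5 | step 10 | 6α-(4-nitrobenzoate) of 16 | CC1(C)C[C@H](O[Si](c3ccccc3)(c3ccccc3)C(C)(C)C)C[C@]2(C)C(CCO[Si](C)(C)C(C)(C)C)=C(CO[Si](c3ccccc3)(c3ccccc3)C(C)(C)C)C[C@H](OC(=O)c3ccc(cc3)[N+](=O)[O-])[C@H]12
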